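## Analysis of the target

- The target 34 is a linear chain of eight benzene rings, lettered A to H from the 2,4,6-trihydroxyphenyl end. The rings are joined by seven diaryl ether oxygens and carry 21 free phenolic hydroxyls (C48H34O28).
- It has no stereocentre and no stable axial chirality, so the problem is one of oxygenation pattern and C–O bond formation only.
- Three ring types recur. Rings B, D and F are 2,6-dihydroxy-1,4-phenylene units whose crowded oxygen (between the two hydroxyls) leads to the next ring. Rings C, E and G are pentaoxygenated. Rings A and H are end caps.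
- Each bridging oxygen sits on a carbon with two oxygenated neighbours in its A-ward ring and on a carbon with at most one such neighbour in its H-ward ring.
- The free polyphenol (pyrogallol- and hydroxyquinol-type rings) oxidises readily in air, above all in base. The protected rings are very electron-rich and open to electrophilic halogenation and oxidation.
- The difficulty is to place 28 oxygens with full regiocontrol and to make seven ether bonds between crowded, electron-rich partners for which nucleophilic aromatic substitution is not available.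
- The strategy rests on ring E. Its five contiguous oxygenated carbons (C3, C4, C5, C6, C1) and single CH (C2) map onto a squarate ester (four oxygenated carbons) plus an aryloxyvinyl unit that brings C1 with the ring D oxygen and C2.

## Retrosynthetic reasoning

**Global deprotection.** The last disconnection cleaves the 21 O–methyl bonds of 34 and leads to permethyl ether 33. Methyl ethers survive organolithium reagents, 110 °C, copper catalysis, hydrogenolysis and acid, so the air-sensitive polyphenol appears only in the final step.

**F–G ether.** 33 is cut between the ring F oxygen and C1 of ring G into six-ring phenol 27 and two-ring bromide 32. This puts the oxygen on the phenol with two ortho methoxy groups and the halogen on a carbon with one ortho substituent, the sense in which copper-catalysed O-arylation tolerates crowding best. 32 is small and can be used in excess. 32 is cut at the ring G oxygen–ring H bond into bromophenol 31 and iodide 23 (the iodide reacts, the bromide stays). 31 goes back through 30 to aldehyde 28.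

**C–D ether.** 27 comes from its methoxymethyl ether 26, which is cut between C6 of ring C and the ring D oxygen into phenol 19 and iodide 25. This is the one junction where the halogen must sit on the crowded carbon, because ring D leaves the key sequence with its C1 oxygen already in place. An iodide is used to compensate, and the coupling is placed at the three-plus-three stage, not at the end.

**E–F ether.** 19 arises from benzyl ether 18 by debenzylation. 18 is cut between the ring E oxygen (on C6) and ring F C1 into phenol 15 and bromide 17. The oxygen is again on the hindered partner. The methoxymethyl group of 17 masks the ring F oxygen that is needed later as nucleophile and is orthogonal to the benzyl group on ring D.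

**Ring E.** 15 is cut at its C1–C6 bond. Retro-tautomerisation and retro-6π-electrocyclisation give a dienylketene, the ring-opened form of cyclobutenone 12. Nothing has to be introduced by aromatic substitution: four oxygenated carbons come from a squarate ester, the fifth and the CH from the aryloxyvinyl group. The only free hydroxyl is on C6, where ring F must go. The forward reaction has to open the four-membered ring with the vinyl group turned toward the ketene and then close the six-membered ring.

**Precursor.** 12 is traced to alkyne 11 by cis-semi-reduction, and 11 to dimethyl squarate 7 and dichlorovinyl ether 6, a masked lithium acetylide. A vinyllithium made from a 2-bromovinyl ether would give 12 more directly. That ether, however, needs addition of bromine to a vinyl ether next to the very nucleophilic tetraoxygenated ring D. The acetylene route uses no electrophilic halogen, is one step shorter, and sets the Z geometry in the reduction. 6 comes from hindered phenol 3 and trichloroethylene 4. 3 comes from quinone 1 by reduction to 2 and benzylation of the unhindered hydroxyl.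

**Rings A to C.** 25 is cut between the ring B oxygen (on C4) and ring C C1 into phenol 22 and diiodide 24. Of the two iodides of 24, the one with a single ortho substituent should react; the other stays for the C–D coupling. 22 comes from 21, which is cut between the ring A oxygen and ring B C1 into phenol 20 and bromide 17, the same building block as for ring F. 24 is made by iodination of 23.

## Alternatives that were turned down

**Alternative 1:** The disconnection removes two bonds on ring G at once, the bond from the ring F oxygen to C1 and a C6–iodine bond.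
- Forward step: the phenoxide of six-ring phenol 27 would add to 3,4,5-trimethoxybenzyne A2. The aryl anion formed next to the methoxy group would be caught by an iodine electrophile to give seven-ring iodide A1. A copper coupling of A1 with 3,4,5-trimethoxyphenol A3 would finish the skeleton.
- For it: an aryne is indifferent to the crowding around the ring F oxygen and needs no metal. The methoxy group beside the triple bond directs the oxygen to the remote aryne carbon and the charge to the near one, which is the required pattern.
- Against it: the anion must be caught by an external iodine source that would also iodinate or oxidise the electron-rich phenoxide, and protonation competes. The aryne precursor adds steps and the step sits at a six-ring stage. The following coupling at the di-ortho-substituted iodide of A1 is as demanding as step 14 but comes one step before the end.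
- Comparison: on steric tolerance at the F–G junction this alternative is stronger than the copper coupling of step 19. The chosen route offers a preformed two-ring bromide 32 instead, so the last ether bond is made in the favourable sense. It also supplies a pentaoxygenated ring with the right pattern, which the aryne step does not.

**Alternative 2:** Ring B is cut at C2–C3 and C6–C1 into a four-carbon and a two-carbon piece.
- Forward step: on heating, cyclobutenone A5 (ring C on its C4 oxygen) would open to a vinylketene and add ynol ether A6 (ring A) in a [2+2] sense. The new cyclobutenone would reopen and close by 6π electrocyclisation (Danheiser benzannulation) to three-ring phenol A4.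
- For it: two C–C bonds and a ring in one operation, convergent union of the ring A and ring C pieces, regiochemistry fixed by the polarity of the ynol ether, and a bromine already on ring C for the next coupling.
- Against it: ring B is the least demanding ring type of the target, and its oxygen pattern can be bought as 1 or 16. A5 is a 2-unsubstituted 4-aryloxycyclobutenone that needs its own synthesis and is prone to premature ring opening. A6 is an ynol ether of a hindered phenol. The free hydroxyl and ethyl ether of A4 are a differentiation the target does not need. Ring C must still be brought in ready-made with its five oxygens.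
- Comparison: on bonds formed per step and on convergence at the ring-forming step this alternative is stronger. The chosen strategy uses the same kind of thermal cyclobutenone chemistry on a pentaoxygenated ring, where a squarate ester supplies four of the five oxygens, and reaches its precursor in five steps from purchasable materials. Both routes need a coupling of a crowded ring C halide with the ring D phenol; the chosen one uses iodide 25, not a bromide.

**Alternative 3:** Ring A is cut between its ether carbon and a neighbouring hydroxyl carbon, which unravels it to a polyketide-type chain.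
- Forward step: ester A8 would cyclise by Claisen acylation of its aryloxy-bearing C6 on the ester carbonyl to give two-ring triol A7.
- For it: it is biomimetic and ring A arrives without protecting groups. The crowded A–B ether is made beforehand by simple O-alkylation of a ring B phenol, without copper. After debenzylation the hindered ring B oxygen of A7 is the right nucleophile for the next coupling.
- Against it: 3,5-dioxo esters prefer to lactonise to 4-hydroxy-2-pyranones or to cyclise by aldol reaction, and C6 is the least acidic carbon of the chain. The three free hydroxyls of A7 must be capped again before six further couplings. The pentaoxygenated rings are not addressed.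
- Comparison: for the A–B bond the alkylation is at least as reliable as step 10. The chosen route needs only that one coupling of purchasable 20 for ring A and puts the ring synthesis where the substitution pattern is hard to buy.

Key step: step 6

Remark on the chemistry: 34 is achiral. Compounds 10, 11, 12 and 14 are racemic and their single stereocentre disappears when ring E becomes aromatic. Compounds 1, 4, 7, 16, 20, 23 and 28 are taken as purchasable.

## Route

Step 1
Reactants: 1 2,6-dimethoxy-1,4-benzoquinone
Product: 2 2,6-dimethoxybenzene-1,4-diol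
Conditions: Na2S2O4, EtOAc–H2O, rt, Ar
Reagents that add atoms: none
Why: Dithionite reduction of a 1,4-benzoquinone to the hydroquinone; the product is kept under argon because it re-oxidises in air.

Step 2
Reactants: 2 2,6-dimethoxybenzene-1,4-diol
Product: 3 4-(benzyloxy)-2,6-dimethoxyphenol
Conditions: BnBr (1.0 equiv), K2CO3 (1.0 equiv), acetone, rt, Ar
Reagents that add atoms: benzyl bromide, BrCc1ccccc1
Why: Williamson ether synthesis; the 4-hydroxyl is meta to both methoxy groups, hence more acidic and unhindered, while the 1-hydroxyl lies between two methoxy groups, so monoalkylation should occur at O4.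

Step 3
Reactants: 3 4-(benzyloxy)-2,6-dimethoxyphenol; 4 trichloroethylene
Product: 6 5-(benzyloxy)-2-{[(E)-1,2-dichloroethenyl]oxy}-1,3-dimethoxybenzene, via dichloroacetylene 5 (not isolated)
Conditions: K2CO3, DMF, 70 °C
Reagents that add atoms: none
Why: Base removes HCl from 4 to give 5 in the flask, and the phenoxide adds anti across the triple bond (nucleophilic addition to a haloalkyne), the standard route to aryl 1,2-dichlorovinyl ethers; the slim linear electrophile tolerates the two ortho methoxy groups.

Step 4
Reactants: 6 5-(benzyloxy)-2-{[(E)-1,2-dichloroethenyl]oxy}-1,3-dimethoxybenzene; 7 dimethyl squarate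
Product: 11 4-{[4-(benzyloxy)-2,6-dimethoxyphenoxy]ethynyl}-2,3,4-trimethoxycyclobut-2-en-1-one (racemic), via chloroethynyl ether 8 (not isolated), via lithium acetylide 9 (not isolated), via lithium alkoxide 10 (not isolated)
Conditions: n-BuLi (2.05 equiv), THF, −78 to −40 °C; 7 (0.9 equiv), −78 °C; MeOTf, −78 to 0 °C
Reagents that add atoms: methyl trifluoromethanesulfonate, COS(=O)(=O)C(F)(F)F
Why: The first equivalent of n-BuLi eliminates HCl to give 8 and the second exchanges chlorine for lithium to give 9, which adds 1,2 to one carbonyl of the squarate ester (standard squarate chemistry); O-methylation of tertiary alkoxide 10 fixes the 4-methoxy group. The new quaternary carbon is racemic, which does not matter because it becomes sp2 in step 6.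

Step 5
Reactants: 11 4-{[4-(benzyloxy)-2,6-dimethoxyphenoxy]ethynyl}-2,3,4-trimethoxycyclobut-2-en-1-one
Product: 12 4-{(Z)-2-[4-(benzyloxy)-2,6-dimethoxyphenoxy]ethenyl}-2,3,4-trimethoxycyclobut-2-en-1-one (racemic)
Conditions: H2 (1 atm), Pd/CaCO3 poisoned with Pb(OAc)2 (Lindlar catalyst), quinoline, EtOAc, rt
Reagents that add atoms: none
Why: Syn delivery of hydrogen from the poisoned palladium surface (Lindlar semi-hydrogenation) gives the (Z)-enol ether; the benzyl ether, the tetrasubstituted vinylogous-ester C=C of the ring and the ketone should not react.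

Step 6
Reactants: 12 4-{(Z)-2-[4-(benzyloxy)-2,6-dimethoxyphenoxy]ethenyl}-2,3,4-trimethoxycyclobut-2-en-1-one
Product: 15 2-[4-(benzyloxy)-2,6-dimethoxyphenoxy]-4,5,6-trimethoxyphenol, via dienylketene 13 (not isolated), via cyclohexadienone 14 (not isolated)
Conditions: toluene (0.02 M, degassed), 110 °C, Ar
Reagents that add atoms: none
Why: Heating opens the cyclobutenone by conrotatory 4π ring opening to dienylketene 13; the 4-methoxy donor turns outward, which places the aryloxyvinyl group on the ketene side of the new C3=C4 bond, and because the opening is reversible a ketene of the other sense returns to 12. Ring E then closes by a thermal disrotatory 6π electrocyclisation in which the ketene carbon bonds to the aryloxy-bearing vinyl carbon (the C1–C6 bond of ring E) to give dienone 14, and a proton shift from its sp3 carbon aromatises it to phenol 15. The closest known reaction type is the Moore rearrangement of squarate-derived 4-alkenyl-4-alkoxycyclobutenones to hydroquinone monoethers; only the aryloxy substituent on the vinyl terminus is new. The (Z)-aryloxy group lies inside the triene, but the other terminus is an sp ketene carbon without substituents, so the steric cost should be small. No stereocentre persists: the quaternary carbon of 12 becomes sp2 on ring opening and the CH(OAr) centre of 14 is lost on tautomerisation. The only selectivity needed is the sense of rotation in the ring opening, secured by the 4-methoxy group; which oxygen is free follows from connectivity, since the former carbonyl carbon becomes C6–OH between C1–OAr and C5–OMe. High dilution and exclusion of air guard against ketene dimerisation and oxidation of the electron-rich phenol.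

Step 7
Reactants: 16 4-bromo-2,6-dimethoxyphenol
Product: 17 5-bromo-1,3-dimethoxy-2-(methoxymethoxy)benzene
Conditions: NaH, MOMCl, THF–DMF, 0 °C to rt
Reagents that add atoms: chloromethyl methyl ether, COCCl
Why: O-alkylation of the sodium phenoxide (acetal protection); the MOM group survives base, copper catalysis and hydrogenolysis and is removed by acid, so it is orthogonal to the benzyl ether of 15.

Step 8
Reactants: 15 2-[4-(benzyloxy)-2,6-dimethoxyphenoxy]-4,5,6-trimethoxyphenol; 17 5-bromo-1,3-dimethoxy-2-(methoxymethoxy)benzene
Product: 18 5-(benzyloxy)-2-{2-[3,5-dimethoxy-4-(methoxymethoxy)phenoxy]-3,4,5-trimethoxyphenoxy}-1,3-dimethoxybenzene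
Conditions: CuI (10 mol %), picolinic acid (20 mol %), K3PO4, DMSO, 100 °C, Ar
Reagents that add atoms: none
Why: Copper-catalysed Ullmann-type O-arylation; these conditions accept phenols with two ortho substituents, and bromide 17 has no ortho substituent, so the crowding is on the nucleophile only.

Step 9
Reactants: 18 5-(benzyloxy)-2-{2-[3,5-dimethoxy-4-(methoxymethoxy)phenoxy]-3,4,5-trimethoxyphenoxy}-1,3-dimethoxybenzene
Product: 19 4-{2-[3,5-dimethoxy-4-(methoxymethoxy)phenoxy]-3,4,5-trimethoxyphenoxy}-3,5-dimethoxyphenol
Conditions: H2 (1 atm), Pd/C, EtOAc–MeOH, rt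
Reagents that add atoms: none
Why: Hydrogenolysis of the benzyl aryl ether; methyl ethers, the MOM acetal and diaryl ethers are inert.

Step 10
Reactants: 20 2,4,6-trimethoxyphenol; 17 5-bromo-1,3-dimethoxy-2-(methoxymethoxy)benzene
Product: 21 1,3-dimethoxy-2-(methoxymethoxy)-5-(2,4,6-trimethoxyphenoxy)benzene
Conditions: CuI (10 mol %), picolinic acid (20 mol %), K3PO4, DMSO, 90 °C, Ar
Reagents that add atoms: none
Why: Ullmann-type O-arylation of a di-ortho-methoxy phenol with an unhindered aryl bromide, the favourable sense; air is excluded because the phenoxide of 20 is easily oxidised.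

Step 11
Reactants: 21 1,3-dimethoxy-2-(methoxymethoxy)-5-(2,4,6-trimethoxyphenoxy)benzene
Product: 22 2,6-dimethoxy-4-(2,4,6-trimethoxyphenoxy)phenol
Conditions: HCl (2 M), MeOH–THF, 50 °C
Reagents that add atoms: none
Why: Acid-catalysed acetal cleavage; methyl and diaryl ethers are stable to dilute methanolic acid.

Step 12
Reactants: 23 5-iodo-1,2,3-trimethoxybenzene
Product: 24 1,2-diiodo-3,4,5-trimethoxybenzene
Conditions: NIS, CF3CO2H, MeCN, rt to 50 °C
Reagents that add atoms: N-iodosuccinimide, O=C1CCC(=O)N1I
Why: Electrophilic aromatic iodination; the two free positions of 23 are equivalent and each is ortho and para to a methoxy group, so a single diiodide should form.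

Step 13
Reactants: 22 2,6-dimethoxy-4-(2,4,6-trimethoxyphenoxy)phenol; 24 1,2-diiodo-3,4,5-trimethoxybenzene
Product: 25 1-[2,6-dimethoxy-4-(2,4,6-trimethoxyphenoxy)phenoxy]-2-iodo-3,4,5-trimethoxybenzene
Conditions: 24 (2 equiv), CuI (10 mol %), picolinic acid (20 mol %), K3PO4, DMSO, 90 °C, Ar
Reagents that add atoms: none
Why: Ullmann-type O-arylation; the iodide on C1 has one ortho substituent while that on C2 lies between iodine and methoxy, so the hindered phenoxide should take C1. Once the aryloxy group is in place the remaining iodide is flanked on both sides and should resist a second coupling, which the excess of 24 also suppresses.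

Step 14
Reactants: 19 4-{2-[3,5-dimethoxy-4-(methoxymethoxy)phenoxy]-3,4,5-trimethoxyphenoxy}-3,5-dimethoxyphenol; 25 1-[2,6-dimethoxy-4-(2,4,6-trimethoxyphenoxy)phenoxy]-2-iodo-3,4,5-trimethoxybenzene
Product: 26 six-ring methoxymethyl ether of rings A to F (ring D oxygen of 19 bonded to the former C–I carbon of 25)
Conditions: CuI (20 mol %), picolinic acid (40 mol %), K3PO4, DMSO, 110 °C, Ar
Reagents that add atoms: none
Why: Ullmann-type O-arylation with the crowding on the electrophile: phenol 19 is unhindered, and an aryl iodide with two ortho substituents is within reach of picolinic acid-ligated monovalent copper at higher loading and temperature. Iodide is used in place of bromide to ease the carbon–halogen activation.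

Step 15
Reactants: 26 six-ring methoxymethyl ether of rings A to F
Product: 27 six-ring phenol of rings A to F (free hydroxyl on C4 of ring F)
Conditions: HCl (2 M), MeOH–THF, 50 °C
Reagents that add atoms: none
Why: Acid-catalysed acetal cleavage as in step 11; the 15 methyl ethers and five diaryl ethers are stable.

Step 16
Reactants: 28 2,3,4-trimethoxybenzaldehyde
Product: 30 2,3,4-trimethoxyphenol, via aryl formate 29 (not isolated)
Conditions: mCPBA, CH2Cl2, 0 °C to rt; aq. NaHCO3 wash; K2CO3 (cat.), MeOH, rt
Reagents that add atoms: 3-chloroperbenzoic acid, OOC(=O)c1cccc(Cl)c1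
Why: Baeyer–Villiger (Dakin-type) oxidation; the electron-rich aryl group migrates to give formate 29, which is methanolysed in the same flask.

Step 17
Reactants: 30 2,3,4-trimethoxyphenol
Product: 31 6-bromo-2,3,4-trimethoxyphenol
Conditions: NBS, i-Pr2NH (10 mol %), CH2Cl2, 0 °C
Reagents that add atoms: N-bromosuccinimide, O=C1CCC(=O)N1Br
Why: Electrophilic bromination directed by the free hydroxyl; the para position is blocked, so bromine should enter ortho to OH at C6, which is also para to the 3-methoxy group, and the amine additive favours ortho bromination of phenols.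

Step 18
Reactants: 31 6-bromo-2,3,4-trimethoxyphenol; 23 5-iodo-1,2,3-trimethoxybenzene
Product: 32 1-bromo-3,4,5-trimethoxy-2-(3,4,5-trimethoxyphenoxy)benzene
Conditions: 23 (1.2 equiv), CuI (10 mol %), picolinic acid (20 mol %), K3PO4, DMSO, 80 °C, Ar
Reagents that add atoms: none
Why: Ullmann-type O-arylation that is chemoselective for C–I over C–Br at 80 °C; the bromide of 31 sits on an electron-rich phenoxide ring, so self-coupling should be slow.

Step 19
Reactants: 27 six-ring phenol of rings A to F; 32 1-bromo-3,4,5-trimethoxy-2-(3,4,5-trimethoxyphenoxy)benzene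
Product: 33 henicosa-O-methyl ether of 34 (all 21 hydroxyls as methyl ethers)
Conditions: 32 (1.5 equiv), CuI (20 mol %), picolinic acid (40 mol %), K3PO4, DMSO, 110 °C, Ar
Reagents that add atoms: none
Why: Ullmann-type O-arylation of the di-ortho-methoxy phenol 27 with a bromide that has one ortho substituent, the favourable sense; the small partner 32 is used in excess.

Step 20
Reactants: 33 henicosa-O-methyl ether of 34
Product: 34 target octamer (CNP0206369.0)
Conditions: BBr3 (excess), CH2Cl2, −78 °C to rt; MeOH, then H2O; Ar, degassed solvents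
Reagents that add atoms: none
Why: Lewis acid-mediated cleavage of aryl methyl ethers; diaryl ether bonds are not cleaved by BBr3. The polyphenol is isolated under argon by reversed-phase chromatography.

## Compound list

1 | 2,6-dimethoxy-1,4-benzoquinone | COC1=CC(=O)C=C(OC)C1=O | starting material
2 | 2,6-dimethoxybenzene-1,4-diol | COc1cc(O)cc(OC)c1O | intermediate
3 | 4-(benzyloxy)-2,6-dimethoxyphenol | COc1cc(OCc2ccccc2)cc(OC)c1O | intermediate
4 | trichloroethylene | ClC=C(Cl)Cl | starting material
5 | dichloroacetylene | ClC#CCl | intermediate (not isolated)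
6 | 5-(benzyloxy)-2-{[(E)-1,2-dichloroethenyl]oxy}-1,3-dimethoxybenzene | Cl/C=C(\Oc1c(OC)cc(OCc2ccccc2)cc1OC)Cl | intermediate
7 | dimethyl squarate (3,4-dimethoxycyclobut-3-ene-1,2-dione) | COC1=C(OC)C(=O)C1=O | starting material
8 | 5-(benzyloxy)-2-[(chloroethynyl)oxy]-1,3-dimethoxybenzene | ClC#COc1c(OC)cc(OCc2ccccc2)cc1OC | intermediate (not isolated)
9 | {[4-(benzyloxy)-2,6-dimethoxyphenoxy]ethynyl}lithium | [Li]C#COc1c(OC)cc(OCc2ccccc2)cc1OC | intermediate (not isolated)
10 | lithium 1-{[4-(benzyloxy)-2,6-dimethoxyphenoxy]ethynyl}-2,3-dimethoxy-4-oxocyclobut-2-en-1-olate (racemic) | [Li+].[O-]C1(C#COc2c(OC)cc(OCc3ccccc3)cc2OC)C(OC)=C(OC)C1=O | intermediate (not isolated)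
11 | 4-{[4-(benzyloxy)-2,6-dimethoxyphenoxy]ethynyl}-2,3,4-trimethoxycyclobut-2-en-1-one (racemic) | COC1=C(OC)C(OC)(C#COc2c(OC)cc(OCc3ccccc3)cc2OC)C1=O | intermediate
12 | 4-{(Z)-2-[4-(benzyloxy)-2,6-dimethoxyphenoxy]ethenyl}-2,3,4-trimethoxycyclobut-2-en-1-one (racemic) | COC1=C(OC)C(OC)(/C=C\Oc2c(OC)cc(OCc3ccccc3)cc2OC)C1=O | intermediate
13 | (3Z,5Z)-6-[4-(benzyloxy)-2,6-dimethoxyphenoxy]-2,3,4-trimethoxyhexa-1,3,5-trien-1-one | O=C=C(OC)/C(OC)=C(OC)\C=C/Oc1c(OC)cc(OCc2ccccc2)cc1OC | intermediate (not isolated)
14 | 6-[4-(benzyloxy)-2,6-dimethoxyphenoxy]-2,3,4-trimethoxycyclohexa-2,4-dien-1-one (racemic) | O=C1C(OC)=C(OC)C(OC)=CC1Oc1c(OC)cc(OCc2ccccc2)cc1OC | intermediate (not isolated)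
15 | 2-[4-(benzyloxy)-2,6-dimethoxyphenoxy]-4,5,6-trimethoxyphenol (rings D and E) | Oc1c(OC)c(OC)c(OC)cc1Oc1c(OC)cc(OCc2ccccc2)cc1OC | intermediate
16 | 4-bromo-2,6-dimethoxyphenol | COc1cc(Br)cc(OC)c1O | starting material
17 | 5-bromo-1,3-dimethoxy-2-(methoxymethoxy)benzene | COCOc1c(OC)cc(Br)cc1OC | intermediate
18 | 5-(benzyloxy)-2-{2-[3,5-dimethoxy-4-(methoxymethoxy)phenoxy]-3,4,5-trimethoxyphenoxy}-1,3-dimethoxybenzene (rings D to F) | COCOc1c(OC)cc(Oc2c(OC)c(OC)c(OC)cc2Oc2c(OC)cc(OCc3ccccc3)cc2OC)cc1OC | intermediate
19 | 4-{2-[3,5-dimethoxy-4-(methoxymethoxy)phenoxy]-3,4,5-trimethoxyphenoxy}-3,5-dimethoxyphenol | COCOc1c(OC)cc(Oc2c(OC)c(OC)c(OC)cc2Oc2c(OC)cc(O)cc2OC)cc1OC | intermediate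
20 | 2,4,6-trimethoxyphenol | COc1cc(OC)c(O)c(OC)c1 | starting material
21 | 1,3-dimethoxy-2-(methoxymethoxy)-5-(2,4,6-trimethoxyphenoxy)benzene | COCOc1c(OC)cc(Oc2c(OC)cc(OC)cc2OC)cc1OC | intermediate
22 | 2,6-dimethoxy-4-(2,4,6-trimethoxyphenoxy)phenol (rings A and B) | COc1cc(Oc2c(OC)cc(OC)cc2OC)cc(OC)c1O | intermediate
23 | 5-iodo-1,2,3-trimethoxybenzene | COc1cc(I)cc(OC)c1OC | starting material
24 | 1,2-diiodo-3,4,5-trimethoxybenzene | COc1cc(I)c(I)c(OC)c1OC | intermediate
25 | 1-[2,6-dimethoxy-4-(2,4,6-trimethoxyphenoxy)phenoxy]-2-iodo-3,4,5-trimethoxybenzene (rings A to C) | COc1cc(Oc2c(OC)cc(Oc3c(OC)cc(OC)cc3OC)cc2OC)c(I)c(OC)c1OC | intermediate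
26 | six-ring methoxymethyl ether, rings A to F: 15 methyl ethers, MOM on the C4 oxygen of ring F | COCOc1c(OC)cc(Oc2c(OC)c(OC)c(OC)cc2Oc2c(OC)cc(Oc3c(Oc4c(OC)cc(Oc5c(OC)cc(OC)cc5OC)cc4OC)cc(OC)c(OC)c3OC)cc2OC)cc1OC | intermediate
27 | six-ring phenol, rings A to F: 15 methyl ethers, free hydroxyl on C4 of ring F | Oc1c(OC)cc(Oc2c(OC)c(OC)c(OC)cc2Oc2c(OC)cc(Oc3c(Oc4c(OC)cc(Oc5c(OC)cc(OC)cc5OC)cc4OC)cc(OC)c(OC)c3OC)cc2OC)cc1OC | intermediate
28 | 2,3,4-trimethoxybenzaldehyde | COc1ccc(C=O)c(OC)c1OC | starting material
29 | 2,3,4-trimethoxyphenyl formate | O=COc1ccc(OC)c(OC)c1OC | intermediate (not isolated)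
30 | 2,3,4-trimethoxyphenol | COc1ccc(O)c(OC)c1OC | intermediate
31 | 6-bromo-2,3,4-trimethoxyphenol | COc1cc(Br)c(O)c(OC)c1OC | intermediate
32 | 1-bromo-3,4,5-trimethoxy-2-(3,4,5-trimethoxyphenoxy)benzene (rings G and H) | COc1cc(Br)c(Oc2cc(OC)c(OC)c(OC)c2)c(OC)c1OC | intermediate
33 | henicosa-O-methyl ether of 34 (eight rings, 21 methyl ethers) | COc1cc(Oc2c(OC)cc(Oc3c(OC)c(OC)c(OC)cc3Oc3c(OC)cc(Oc4c(Oc5c(OC)cc(Oc6c(OC)cc(OC)cc6OC)cc5OC)cc(OC)c(OC)c4OC)cc3OC)cc2OC)c(Oc2cc(OC)c(OC)c(OC)c2)c(OC)c1OC | intermediate
34 | CNP0206369.0, the free octameric polyphenol | Oc1cc(O)c(Oc2cc(O)c(Oc3cc(O)c(O)c(O)c3Oc3cc(O)c(Oc4cc(O)c(O)c(O)c4Oc4cc(O)c(Oc5cc(O)c(O)c(O)c5Oc5cc(O)c(O)c(O)c5)c(O)c4)c(O)c3)c(O)c2)c(O)c1 | target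

## Step count and least certain steps

Total step count: 20. Longest linear sequence: 12 steps (steps 1 to 6, 8, 9, 14, 15, 19 and 20).

**Step 6 (key step).** The 6π closure may be slowed by the aryloxy group that points into the triene. The reversibly formed ketene could then drain into dimerisation or addition of adventitious nucleophiles, and the electron-rich phenol may oxidise at 110 °C. Fallback: ring E is taken from the aromatic pool. Setting out from 3, bromophenol 31 of step 17 would be protected (NaH, MOMCl) as 1-bromo-3,4,5-trimethoxy-2-(methoxymethoxy)benzene F1. F1 would be coupled with 3 under the conditions of step 8 to give 5-(benzyloxy)-1,3-dimethoxy-2-[3,4,5-trimethoxy-2-(methoxymethoxy)phenoxy]benzene F2. Methanolic HCl would then remove the acetal and the route is rejoined at 15.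

**Step 14.** Activation of the di-ortho-substituted, electron-rich C–I bond by copper may be slower than reductive loss of iodine from 25 and oxidative degradation of the phenoxide of 19. Fallback: the polarity is reversed and palladium replaces copper. Setting out from 19 and 25, phenol 19 would be converted (Tf2O, pyridine) into 4-{2-[3,5-dimethoxy-4-(methoxymethoxy)phenoxy]-3,4,5-trimethoxyphenoxy}-3,5-dimethoxyphenyl trifluoromethanesulfonate F3. Iodide 25 would be hydroxylated (Pd2(dba)3, tBuXPhos, KOH, dioxane–H2O, 100 °C) to 6-[2,6-dimethoxy-4-(2,4,6-trimethoxyphenoxy)phenoxy]-2,3,4-trimethoxyphenol F4. Palladium-catalysed C–O coupling of F4 with F3 (Pd(OAc)2, tBuXPhos, K3PO4, toluene, 100 °C) would rejoin the route at 26.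

**Step 13.** Arylation at the more crowded C–I bond, double arylation, or reductive loss of the spectator iodine may erode the yield of the single regioisomer. Fallback: the two halogens are made different. Setting out from 23, bromination (NBS, MeCN) would give 2-bromo-1-iodo-3,4,5-trimethoxybenzene F5. Coupling with 22 under the conditions of step 13 would occur at the C–I bond and give 2-bromo-1-[2,6-dimethoxy-4-(2,4,6-trimethoxyphenoxy)phenoxy]-3,4,5-trimethoxybenzene F6. Bromine–lithium exchange (n-BuLi, THF, −78 °C) would give {2-[2,6-dimethoxy-4-(2,4,6-trimethoxyphenoxy)phenoxy]-4,5,6-trimethoxyphenyl}lithium F7, and quenching with I2 would rejoin the route at 25.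

**Step 5.** Over-reduction of the enol ether, hydrogenolysis of the tertiary C–OMe bond, or hydration of the ynol ether on handling may compete with clean semi-hydrogenation. Fallback: the Z-alkene is brought in as a vinyllithium.
- Setting out from 3, alkylation with 1,2-dibromoethane (K2CO3, DMF) would give 5-(benzyloxy)-2-(2-bromoethoxy)-1,3-dimethoxybenzene F8.
- Elimination (KOtBu, THF) would give 5-(benzyloxy)-2-(ethenyloxy)-1,3-dimethoxybenzene F9.
- Br2 would be titrated in at −78 °C, to limit bromination of ring D, to give 5-(benzyloxy)-2-(1,2-dibromoethoxy)-1,3-dimethoxybenzene F10 (racemic, not isolated). DBU would convert this into 5-(benzyloxy)-2-{[(Z)-2-bromoethenyl]oxy}-1,3-dimethoxybenzene F11.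
- t-BuLi (2 equiv, THF, −78 °C) would give {(Z)-2-[4-(benzyloxy)-2,6-dimethoxyphenoxy]ethenyl}lithium F12, in which lithium and oxygen are cis so that anti elimination is not possible.
- Addition to 7 would give lithium 1-{(Z)-2-[4-(benzyloxy)-2,6-dimethoxyphenoxy]ethenyl}-2,3-dimethoxy-4-oxocyclobut-2-en-1-olate F13 (racemic), and MeOTf would rejoin the route at 12.

**Step 20.** Cleavage may stop short at some of the 21 methyl ethers, and the free polyphenol may oxidise during isolation. Fallback: isolation through a stable derivative. Setting out from 33, the crude product of the BBr3 reaction would be acetylated (Ac2O, pyridine) to the henicosaacetate of 34 F14. F14 is stable in air and can be separated from partly methylated material on silica. Acid-catalysed methanolysis (HCl, MeOH, degassed) would then give 34.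

## Further compounds

F1 | step 6 | 1-bromo-3,4,5-trimethoxy-2-(methoxymethoxy)benzene | COCOc1c(Br)cc(OC)c(OC)c1OC
F2 | step 6 | 5-(benzyloxy)-1,3-dimethoxy-2-[3,4,5-trimethoxy-2-(methoxymethoxy)phenoxy]benzene | COCOc1c(OC)c(OC)c(OC)cc1Oc1c(OC)cc(OCc2ccccc2)cc1OC
F3 | step 14 | 4-{2-[3,5-dimethoxy-4-(methoxymethoxy)phenoxy]-3,4,5-trimethoxyphenoxy}-3,5-dimethoxyphenyl trifluoromethanesulfonate | COCOc1c(OC)cc(Oc2c(OC)c(OC)c(OC)cc2Oc2c(OC)cc(OS(=O)(=O)C(F)(F)F)cc2OC)cc1OC
F4 | step 14 | 6-[2,6-dimethoxy-4-(2,4,6-trimethoxyphenoxy)phenoxy]-2,3,4-trimethoxyphenol | COc1cc(Oc2c(OC)cc(Oc3c(OC)cc(OC)cc3OC)cc2OC)c(O)c(OC)c1OC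
F5 | step 13 | 2-bromo-1-iodo-3,4,5-trimethoxybenzene | COc1cc(I)c(Br)c(OC)c1OC
F6 | step 13 | 2-bromo-1-[2,6-dimethoxy-4-(2,4,6-trimethoxyphenoxy)phenoxy]-3,4,5-trimethoxybenzene | COc1cc(Oc2c(OC)cc(Oc3c(OC)cc(OC)cc3OC)cc2OC)c(Br)c(OC)c1OC
F7 | step 13 | {2-[2,6-dimethoxy-4-(2,4,6-trimethoxyphenoxy)phenoxy]-4,5,6-trimethoxyphenyl}lithium | [Li]c1c(Oc2c(OC)cc(Oc3c(OC)cc(OC)cc3OC)cc2OC)cc(OC)c(OC)c1OC
F8 | step 5 | 5-(benzyloxy)-2-(2-bromoethoxy)-1,3-dimethoxybenzene | BrCCOc1c(OC)cc(OCc2ccccc2)cc1OC
F9 | step 5 | 5-(benzyloxy)-2-(ethenyloxy)-1,3-dimethoxybenzene | C=COc1c(OC)cc(OCc2ccccc2)cc1OC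
F10 | step 5 | 5-(benzyloxy)-2-(1,2-dibromoethoxy)-1,3-dimethoxybenzene (racemic) | BrCC(Br)Oc1c(OC)cc(OCc2ccccc2)cc1OC
F11 | step 5 | 5-(benzyloxy)-2-{[(Z)-2-bromoethenyl]oxy}-1,3-dimethoxybenzene | Br/C=C\Oc1c(OC)cc(OCc2ccccc2)cc1OC
F12 | step 5 | {(Z)-2-[4-(benzyloxy)-2,6-dimethoxyphenoxy]ethenyl}lithium | [Li]/C=C\Oc1c(OC)cc(OCc2ccccc2)cc1OC
F13 | step 5 | lithium 1-{(Z)-2-[4-(benzyloxy)-2,6-dimethoxyphenoxy]ethenyl}-2,3-dimethoxy-4-oxocyclobut-2-en-1-olate (racemic) | [Li+].[O-]C1(/C=C\Oc2c(OC)cc(OCc3ccccc3)cc2OC)C(OC)=C(OC)C1=O
F14 | step 20 | henicosaacetate of 34 (all 21 hydroxyls as acetates) | CC(=O)Oc1cc(OC(C)=O)c(Oc2cc(OC(C)=O)c(Oc3cc(OC(C)=O)c(OC(C)=O)c(OC(C)=O)c3Oc3cc(OC(C)=O)c(Oc4cc(OC(C)=O)c(OC(C)=O)c(OC(C)=O)c4Oc4cc(OC(C)=O)c(Oc5cc(OC(C)=O)c(OC(C)=O)c(OC(C)=O)c5Oc5cc(OC(C)=O)c(OC(C)=O)c(OC(C)=O)c5)c(OC(C)=O)c4)c(OC(C)=O)c3)c(OC(C)=O)c2)c(OC(C)=O)c1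
A1 | alternative 1 | seven-ring aryl iodide, rings A to G, iodine on C6 of ring G | COc1cc(OC)c(Oc2cc(OC)c(Oc3cc(OC)c(OC)c(OC)c3Oc3cc(OC)c(Oc4cc(OC)c(OC)c(OC)c4Oc4cc(OC)c(Oc5cc(OC)c(OC)c(OC)c5I)c(OC)c4)c(OC)c3)c(OC)c2)c(OC)c1
A2 | alternative 1 | 3,4,5-trimethoxybenzyne | COC1=C(OC)C(OC)=CC#C1
A3 | alternative 1 | 3,4,5-trimethoxyphenol | COc1cc(O)cc(OC)c1OC
A4 | alternative 2 | three-ring phenol, rings A to C, free hydroxyl on C3 and ethyl ether on C5 of ring B, bromine on C6 of ring C | CCOc1cc(Oc2c(OC)cc(OC)cc2OC)cc(O)c1Oc1cc(OC)c(OC)c(OC)c1Br
A5 | alternative 2 | 4-(2-bromo-3,4,5-trimethoxyphenoxy)-3-ethoxycyclobut-2-en-1-one (racemic) | CCOC1=CC(=O)C1Oc1cc(OC)c(OC)c(OC)c1Br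
A6 | alternative 2 | 2-(ethynyloxy)-1,3,5-trimethoxybenzene | C#COc1c(OC)cc(OC)cc1OC
A7 | alternative 3 | 2-[4-(benzyloxy)-3,5-dimethoxyphenoxy]benzene-1,3,5-triol | Oc1cc(O)c(Oc2cc(OC)c(OCc3ccccc3)c(OC)c2)c(O)c1
A8 | alternative 3 | methyl 6-[4-(benzyloxy)-3,5-dimethoxyphenoxy]-3,5-dioxohexanoate | COC(=O)CC(=O)CC(=O)COc1cc(OC)c(OCc2ccccc2)c(OC)c1
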